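Amounts first: in each flask I add Q and E into one open sum, the part of the charge not yet turned into D or X, and I ask where that sum stands still.

in all of them: L 0.05 mol%
- north-east: Q 0.40 M; temperature 5 °C; run made earlier
- south-west: Q 0.60 M; temperature 24 °C; run made earlier
- Saturday's: Q 0.80 M; temperature 20 °C; time 10 d
- Friday's: Q 0.80 M; temperature 28 °C; time 10 d

| run | time / d | E / % | Q / % | D / % | X / % |
|---|---|---|---|---|---|
| north-east | 2.00 | 4.5 | 57.3 | 37.2 | 1.1 |
| north-east | 6.00 | 7.5 | 25.3 | 64.7 | 2.6 |
| north-east | 10.0 | 7.8 | 14.1 | 72.2 | 5.7 |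
| north-east | 15.0 | 8.4 | 8.5 | 75.9 | 7.6 |
| south-west | 0.625 | 20.0 | 33.5 | 40.2 | 4.5 |
| south-west | 1.67 | 22.0 | 18.0 | 49.9 | 11.0 |
| south-west | 3.00 | 22.3 | 14.9 | 50.6 | 12.5 |
| south-west | 8.00 | 22.9 | 15.0 | 50.4 | 12.9 |

(standard deviation of a reading: 0.5 percentage points)

- which of these there is most of at the end, counted by the Q in it, Saturday's (X / E / Q / D)
- which of these there is most of at the end, counted by the Q in it, Friday's (X / E / Q / D)
- how much there is at the end of the one of these that leads, in percent of the Q charged: Saturday's
- how much there is at the end of the one of these that leads, in percent of the Q charged: Friday's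



I call the natural logarithm of the charge over the open sum the reach, W. The loading is the same in every flask, so L charged goes with Q charged. I assume that W grows in step with it and divide by the starting concentration of Q, which gives the reach per molar, w.

Now the ladder of times, from my own reckoning. In the south-west run, the growth of W fades from one interval to the next at 1.37 d⁻¹. The open sum then stands near 37.9% with Q and E both present, so I read this as the work of L fading, and w there is 1.62 M⁻¹. In the north-east run the fading is slower, at 0.148 d⁻¹, and adding the tail still to come gives w of 5.05 M⁻¹.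

I interpolate the logarithms linearly in temperature. The fading lives come to 0.456 d for Friday's and 1.16 d for Saturday's, both shorter than the 10 d allowed, so I reckon a stopping point and not a rate. At 20 °C the reach per molar is 2.05 M⁻¹, and at 28 °C it is 1.27 M⁻¹. The open sum is then 19.3% in Saturday's and 36.1% in Friday's. The selectivity for D, D over D plus X, interpolated the same way from the last readings, then gives D of 66.2% in Saturday's and 49.3% in Friday's, more than the open sum in each.

The forecast also puts D in the lead in both flasks, but with 54% for Saturday's and 43% for Friday's, below my figures. Its ground differs: “I treat the steps as unimolecular equilibria, with concentration having little effect”.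

The flasks end with D leading, at 68.0% in Saturday's and 51.5% in Friday's.

    Q ⇌ E (K = 1.67, k = 5.09 × 10⁻⁶ s⁻¹, Ea = 110 kJ mol⁻¹, ΔH = −12.0 kJ mol⁻¹)
    Q + L → L + D (k = 0.0461 M⁻¹ s⁻¹, Ea = 48.0 kJ mol⁻¹)
    L + E → L + X (k = 0.0316 M⁻¹ s⁻¹, Ea = 57.0 kJ mol⁻¹)
    L → Z (k = 1.01 × 10⁻⁵ s⁻¹, Ea = 91.0 kJ mol⁻¹)
    (constants at 20 °C)

In Saturday's, L is down to 1.27% of its charge at 5.00 d, with Z at 98.7% and D at 67.8%. The Q and E left there at the end give w of 2.07 M⁻¹, beside my 2.05 M⁻¹. For the flask like Saturday's but with 0.20 M of Q, 2.05 M⁻¹ gives an open sum of 66.4%. That flask ends with Q 24.7% and E 41.3%, together 66.0%.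

The earlier runs and the new flask come from a simulation on assumed constants, noise included.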